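**Plan**

1. Retrosynthetic cuts, in order: O–C18 of the pendant lactone (ring E), back to a cis-β-lactone by reversing a 1,2-hydride/oxygen dyotropic shift; C19–C20 and C19–O (aldehyde plus methylketene); N4–C9a and N4–C3 (pyrrole ring A and azepane ring B together); C1–C2 (enolate propargylation); C12–C13 (tethered Michael addition, ring D); C10–ethyl and C9–C8 (ethylation and conjugate addition on a quinone monoketal, ring C).
2. Forward order: ring C is carried from the monoketal, ring D is annulated onto it, rings A and B are closed in one operation from an azido alkynyl ketone, and ring E is made last from the side-chain aldehyde by [2+2] cycloaddition and ring expansion.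
3. Enabling feature: C18 sits directly on C3 of the electron-rich N4 pyrrole (ring A) and next to the C19 methylene, so a hydride on C18 can move to C19 as a strained C19–O bond ionises, with the pyrrole nitrogen carrying the charge (azafulvenium) until the carboxylate closes on C18.
4. Stereochemistry: C9 from a chiral copper catalyst; C10 by trans alkylation; C11 by Luche reduction then Mitsunobu inversion; C12 by the tether (cis fusion); C13 by convex-face protonation; C19 and C20 from a cinchona catalyst; C18 by transfer from C19 in the ring expansion (cis-β-lactone to trans-γ-lactone).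

Key step: step 16

Numbering: Stemona-type locants are used throughout: N4; pyrrole (ring A) C1, C2, C3, C9a; azepane (ring B) C5–C9; cyclohexane (ring C) C9, C10 (ethyl), C11, C12, C1, C9a; fused lactone (ring D) C11–O–C14(=O)–C13(CH3)–C12; pendant lactone (ring E) O–C18–C19–C20(CH3)–C21(=O) with C18 on C3.

Assumption: the (R,S)-configured ferrocenyl diphosphine in step 2 and O-trimethylsilylquinidine in step 15 are taken to give the senses of induction drawn; if either proves opposite, the mirror-image ligand or the quinine-derived pseudoenantiomer would be used.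

**Step 1**
Reactants: 1 1-bromo-4-chlorobutane
Product: 2 (4-chlorobutyl)magnesium bromide
Conditions: Mg turnings, Et2O, 0 °C → rt; used as a titrated solution
Reagents that add atoms: magnesium, [Mg]
Why: Grignard reagent formation by insertion of magnesium into the C–Br bond, which is much faster than insertion into the C–Cl bond, should give the chloro-functionalised one-to-one organomagnesium reagent needed for the conjugate addition.

**Step 2**
Reactants: 3 4,4-dimethoxycyclohexa-2,5-dien-1-one; 2 (4-chlorobutyl)magnesium bromide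
Product: 5 {[(3R)-3-(4-chlorobutyl)-4,4-dimethoxycyclohexa-1,5-dien-1-yl]oxy}trimethylsilane, via magnesium enolate 4 (not isolated)
Conditions: CuBr·SMe2 (5 mol%), (R)-1-[(S)-2-(diphenylphosphino)ferrocenyl]ethyldicyclohexylphosphine (6 mol%), tBuOMe, −78 °C, slow addition of 2; then Me3SiCl, Et3N, DMPU, −78 → 0 °C
Reagents that add atoms: trimethylsilyl chloride, C[Si](C)(C)Cl
Why: Copper-catalysed asymmetric conjugate addition of a Grignard reagent (ferrocenyl diphosphine ligand) to the cross-conjugated dienone monoketal should differentiate the enantiotopic faces of 3 and set C9 by catalyst control, and O-silylation of the magnesium enolate fixes the enolate regiochemistry for the alkylation that follows.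

**Step 3**
Reactants: 5 silyl dienol ether
Product: 7 (5R,6R)-5-(4-chlorobutyl)-6-ethyl-4,4-dimethoxycyclohex-2-en-1-one, via lithium enolate 6 (not isolated)
Conditions: MeLi, THF, 0 °C; then EtI (excess), DMPU, −78 → −20 °C
Reagents that add atoms: iodoethane, CCI
Why: Si–O cleavage with MeLi releases the regiodefined lithium enolate, whose C-ethylation (enolate alkylation) by excess iodoethane should outrun attack on the far less reactive primary chloride and occur anti to the adjacent C9 chain to set C10 trans; C10 is epimerisable and trans is also the thermodynamic arrangement, while C9 cannot epimerise at this stage.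

**Step 4**
Reactants: 7 enone ketal
Product: 8 (1R,5R,6R)-5-(4-chlorobutyl)-6-ethyl-4,4-dimethoxycyclohex-2-en-1-ol
Conditions: NaBH4, CeCl3·7H2O, MeOH, −78 °C
Reagents that add atoms: none
Why: Luche reduction gives clean 1,2-reduction of the enone, and axial hydride delivery to the half-chair with both ring substituents equatorial should give the equatorial C11 alcohol trans to the ethyl group, the configuration needed for inversion in step 5.

**Step 5**
Reactants: 8 allylic alcohol; 9 2-(phenylsulfonyl)acetic acid
Product: 10 (1S,5R,6R)-5-(4-chlorobutyl)-6-ethyl-4,4-dimethoxycyclohex-2-en-1-yl 2-(phenylsulfonyl)acetate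
Conditions: PPh3, DIAD, toluene, 0 °C → rt
Reagents that add atoms: none
Why: Mitsunobu esterification with an acidic carboxylic acid proceeds with SN2 inversion at the allylic carbinol, placing the C11–O bond cis to the ethyl group and installing the sulfonyl-activated two-carbon tether for lactone annulation in the same operation.

**Step 6**
Reactants: 10 ketal ester
Product: 11 (1S,5R,6R)-5-(4-chlorobutyl)-6-ethyl-4-oxocyclohex-2-en-1-yl 2-(phenylsulfonyl)acetate
Conditions: 1 M aq HCl, THF, 0 °C
Reagents that add atoms: water, O
Why: Mild acid hydrolysis of the allylic dimethyl ketal unmasks the C9a ketone and so transposes the enone, making C12 its electrophilic β-carbon next to the acyloxy-bearing C11; the ester survives, and C9, now epimerisable, already has the thermodynamic trans arrangement.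

**Step 7**
Reactants: 11 enone ester
Product: 13 (3aS,6R,7R,7aR)-6-(4-chlorobutyl)-7-ethyl-3-methyl-3-(phenylsulfonyl)hexahydro-1-benzofuran-2,5-dione (C3 epimers), via sulfonyl lactone 12 (not isolated)
Conditions: Cs2CO3, MeCN, 0 °C → rt; then MeI, rt
Reagents that add atoms: iodomethane, CI
Why: Intramolecular Michael addition of the sulfonyl-stabilised carbanion (5-exo-trig) can reach C12 only from the face of the C11 oxygen, so the γ-lactone is cis-fused and C12 is set by the tether; the acidic sulfonyl lactone is then C-methylated in the same pot, the C13 configuration being immaterial until step 8.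

**Step 8**
Reactants: 13 methylated sulfonyl lactone
Product: 14 (3S,3aR,6R,7R,7aR)-6-(4-chlorobutyl)-7-ethyl-3-methylhexahydro-1-benzofuran-2,5-dione
Conditions: SmI2, THF/MeOH, −78 °C
Reagents that add atoms: none
Why: Reductive desulfonylation with SmI2 cleaves the C–S bond α to the lactone carbonyl much faster than it reduces the unactivated ketone or the chloride, and kinetic protonation of the samarium enolate from the convex face of the cis-fused bicycle (anti to the C12–C1 bond) should set C13 with the methyl group on the concave face, as in the target.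

**Step 9**
Reactants: 15 4-chlorobut-2-yn-1-ol
Product: 17 tert-butyl[(4-iodobut-2-yn-1-yl)oxy]dimethylsilane, via chloride silyl ether 16 (not isolated)
Conditions: TBSCl, imidazole, DMF, 0 °C → rt; then NaI, rt, dark
Reagents that add atoms: tert-butyldimethylsilyl chloride, CC(C)(C)[Si](C)(C)Cl; sodium iodide, [Na+].[I-]
Why: Silylation of the primary alcohol followed by Finkelstein exchange converts the propargylic chloride into the more reactive iodide without isolating the intermediate.

**Step 10**
Reactants: 14 keto lactone; 17 propargylic iodide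
Product: 19 (3S,3aR,6R,7R,7aR)-4-[4-(tert-butyldimethylsilyloxy)but-2-yn-1-yl]-6-(4-chlorobutyl)-7-ethyl-3-methylhexahydro-1-benzofuran-2,5-dione (C4 epimers), via lithium enolate 18 (not isolated)
Conditions: LiN(SiMe3)2 (1.0 equiv), THF, −78 °C; then 17, DMPU, −78 → −40 °C
Reagents that add atoms: none
Why: Kinetic deprotonation with one equivalent of base at −78 °C should occur at the less substituted ketone α-methylene (C1) and not at C9–H or the less acidic lactone C13–H, and the enolate is C-alkylated by the propargylic iodide (enolate alkylation); the new C1 centre is lost later on aromatisation.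

**Step 11**
Reactants: 19 chloro alkynyl ketone
Product: 20 (3S,3aR,6R,7R,7aR)-6-(4-azidobutyl)-4-[4-(tert-butyldimethylsilyloxy)but-2-yn-1-yl]-7-ethyl-3-methylhexahydro-1-benzofuran-2,5-dione (C4 epimers)
Conditions: NaN3, DMF, 60 °C
Reagents that add atoms: sodium azide, [Na+].[N-]=[N+]=[N-]
Why: SN2 displacement of the primary chloride by azide introduces N4 in masked form, and the weakly basic azide does not epimerise C13.

**Step 12**
Reactants: 20 azido alkynyl ketone
Product: 23 tetracyclic pyrrole (rings A–D of the target) carrying a 2-(tert-butyldimethylsilyloxy)ethyl group on C3, via iminophosphorane 21 (not isolated), via cyclic imine 22 (not isolated)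
Conditions: PPh3 (1.0 equiv), toluene, rt → 90 °C; then (Ph3P)AuNTf2 (5 mol%), 60 °C
Reagents that add atoms: none
Why: Staudinger reaction gives an iminophosphorane that closes the seven-membered ring by intramolecular aza-Wittig reaction with the C9a ketone, and monovalent-gold activation of the alkyne then triggers 5-exo-dig attack of the imine/enamine nitrogen on C3 and tautomerisation to the aromatic pyrrole (the intramolecular form of the amine plus 4-ynone pyrrole synthesis); C9 can epimerise through the enamine, but trans to the ethyl group is the thermodynamic arrangement.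

**Step 13**
Reactants: 23 silyl ether
Product: 24 the corresponding tetracyclic pyrrole carrying a 2-hydroxyethyl group on C3
Conditions: Bu4NF, AcOH, THF, 0 °C → rt
Reagents that add atoms: none
Why: Fluoride-mediated silyl ether cleavage, buffered with acetic acid so that the lactone α-centre C13 is not epimerised.

**Step 14**
Reactants: 24 primary alcohol
Product: 25 the corresponding tetracyclic pyrrole carrying a 2-oxoethyl group on C3 (pyrrol-2-ylacetaldehyde)
Conditions: SO3·pyridine, DMSO, Et3N, CH2Cl2, 0 °C
Reagents that add atoms: none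
Why: Parikh–Doering oxidation gives the aldehyde under non-acidic, non-electrophilic conditions that spare the electron-rich pyrrole; the enolisable aldehyde is used at once.

**Step 15**
Reactants: 25 aldehyde
Product: 26 cis-β-lactone, the tetracyclic pyrrole carrying a [(2R,3S)-3-methyl-4-oxooxetan-2-yl]methyl group on C3, i.e. a (3S,4R)-3-methyl-4-(pyrrolylmethyl)oxetan-2-one
Conditions: EtCOCl, iPr2NEt, O-trimethylsilylquinidine (10 mol%), LiClO4, CH2Cl2/Et2O, −78 °C
Reagents that add atoms: propanoyl chloride, CCC(Cl)=O
Why: Cinchona-alkaloid/LiClO4-catalysed acyl halide–aldehyde cyclocondensation (formal [2+2] of methylketene, formed in the flask, with the aldehyde through a chiral ammonium enolate) should give the cis-3,4-disubstituted β-lactone, with C19 and C20 set by the catalyst independently of the remote core stereocentres.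

**Step 16**
Reactants: 26 cis-β-lactone
Product: 27 CNP0232452.1, (9R,10R,11R,12S,13S,18R,20S)-configured target
Conditions: MgBr2·OEt2, CH2Cl2, −40 → 0 °C
Reagents that add atoms: none
Why: Coordination of MgBr2 to the β-lactone carbonyl weakens the strained C19–O bond, and as it ionises the C18–H bond antiperiplanar to it migrates as hydride to C19 while the carboxylate oxygen closes on C18, whose developing positive charge is delocalised into the N4–C3 pyrrole ring (azafulvenium character). The closest known reaction type is the Lewis-acid-promoted dyotropic (Wagner–Meerwein) ring expansion of β-lactones to γ-butyrolactones with 1,2-hydride or alkyl shift. Ring E is closed by O–C18 bond formation, a 5-exo-trig capture of the azafulvenium carbon that expands the four-membered ring to the five-membered one and is driven by release of β-lactone strain. The new C18 stereocentre is controlled by the C19 stereocentre of 26, which is consumed in the process: oxygen enters C18 anti to the departing hydride, and with the pyrrolyl group anti to C20 in the reactive rotamer the (3S,4R)-cis-β-lactone should give the (18R,20S)-trans-γ-lactone, C20 being untouched. The step needs hydride instead of pyrrolyl migration and retention of stereochemical memory; the cis methyl group on C20 disfavours the rotamer that would place the pyrrolyl group antiperiplanar to C19–O, and a tight magnesium carboxylate/azafulvenium ion pair at low temperature in a non-polar solvent should collapse before rotation about C18–C19. Because oxidation at C18 is paid for by reduction at C19, no external oxidant is needed and the other pyrrolylic C–H bonds (C9–H, C12–H) are not at risk.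

**Compound list**

1 | 1-bromo-4-chlorobutane | ClCCCCBr | starting material
2 | (4-chlorobutyl)magnesium bromide | ClCCCC[Mg]Br | intermediate
3 | 4,4-dimethoxycyclohexa-2,5-dien-1-one | COC1(OC)C=CC(=O)C=C1 | starting material
4 | bromomagnesium (3R)-3-(4-chlorobutyl)-4,4-dimethoxycyclohexa-1,5-dien-1-olate (magnesium enolate) | Br[Mg]OC1=C[C@@H](CCCCCl)C(OC)(OC)C=C1 | intermediate
5 | {[(3R)-3-(4-chlorobutyl)-4,4-dimethoxycyclohexa-1,5-dien-1-yl]oxy}trimethylsilane | C[Si](C)(C)OC1=C[C@@H](CCCCCl)C(OC)(OC)C=C1 | intermediate
6 | lithium (3R)-3-(4-chlorobutyl)-4,4-dimethoxycyclohexa-1,5-dien-1-olate | [Li]OC1=C[C@@H](CCCCCl)C(OC)(OC)C=C1 | intermediate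
7 | (5R,6R)-5-(4-chlorobutyl)-6-ethyl-4,4-dimethoxycyclohex-2-en-1-one | CC[C@H]1C(=O)C=CC(OC)(OC)[C@@H]1CCCCCl | intermediate
8 | (1R,5R,6R)-5-(4-chlorobutyl)-6-ethyl-4,4-dimethoxycyclohex-2-en-1-ol | CC[C@H]1[C@H](O)C=CC(OC)(OC)[C@@H]1CCCCCl | intermediate
9 | 2-(phenylsulfonyl)acetic acid | OC(=O)CS(=O)(=O)c1ccccc1 | starting material
10 | (1S,5R,6R)-5-(4-chlorobutyl)-6-ethyl-4,4-dimethoxycyclohex-2-en-1-yl 2-(phenylsulfonyl)acetate | CC[C@H]1[C@@H](OC(=O)CS(=O)(=O)c2ccccc2)C=CC(OC)(OC)[C@@H]1CCCCCl | intermediate
11 | (1S,5R,6R)-5-(4-chlorobutyl)-6-ethyl-4-oxocyclohex-2-en-1-yl 2-(phenylsulfonyl)acetate | CC[C@H]1[C@@H](OC(=O)CS(=O)(=O)c2ccccc2)C=CC(=O)[C@@H]1CCCCCl | intermediate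
12 | (3aS,6R,7R,7aR)-6-(4-chlorobutyl)-7-ethyl-3-(phenylsulfonyl)hexahydro-1-benzofuran-2,5-dione (C3 epimers) | CC[C@H]1[C@H]2OC(=O)C(S(=O)(=O)c3ccccc3)[C@H]2CC(=O)[C@@H]1CCCCCl | intermediate
13 | (3aS,6R,7R,7aR)-6-(4-chlorobutyl)-7-ethyl-3-methyl-3-(phenylsulfonyl)hexahydro-1-benzofuran-2,5-dione (C3 epimers) | CC[C@H]1[C@H]2OC(=O)C(C)(S(=O)(=O)c3ccccc3)[C@H]2CC(=O)[C@@H]1CCCCCl | intermediate
14 | (3S,3aR,6R,7R,7aR)-6-(4-chlorobutyl)-7-ethyl-3-methylhexahydro-1-benzofuran-2,5-dione | CC[C@H]1[C@H]2OC(=O)[C@@H](C)[C@H]2CC(=O)[C@@H]1CCCCCl | intermediate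
15 | 4-chlorobut-2-yn-1-ol | OCC#CCCl | starting material
16 | tert-butyl[(4-chlorobut-2-yn-1-yl)oxy]dimethylsilane | CC(C)(C)[Si](C)(C)OCC#CCCl | intermediate
17 | tert-butyl[(4-iodobut-2-yn-1-yl)oxy]dimethylsilane | CC(C)(C)[Si](C)(C)OCC#CCI | intermediate
18 | lithium enolate of 14 (C1–C9a enolate; benzofuranone C4–C5) | CC[C@H]1[C@H]2OC(=O)[C@@H](C)[C@H]2C=C(O[Li])[C@@H]1CCCCCl | intermediate
19 | (3S,3aR,6R,7R,7aR)-4-[4-(tert-butyldimethylsilyloxy)but-2-yn-1-yl]-6-(4-chlorobutyl)-7-ethyl-3-methylhexahydro-1-benzofuran-2,5-dione (C4 epimers) | CC[C@H]1[C@H]2OC(=O)[C@@H](C)[C@H]2C(CC#CCO[Si](C)(C)C(C)(C)C)C(=O)[C@@H]1CCCCCl | intermediate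
20 | (3S,3aR,6R,7R,7aR)-6-(4-azidobutyl)-4-[4-(tert-butyldimethylsilyloxy)but-2-yn-1-yl]-7-ethyl-3-methylhexahydro-1-benzofuran-2,5-dione (C4 epimers) | CC[C@H]1[C@H]2OC(=O)[C@@H](C)[C@H]2C(CC#CCO[Si](C)(C)C(C)(C)C)C(=O)[C@@H]1CCCCN=[N+]=[N-] | intermediate
21 | iminophosphorane of 20 (N=PPh3 in place of the azide) | CC[C@H]1[C@H]2OC(=O)[C@@H](C)[C@H]2C(CC#CCO[Si](C)(C)C(C)(C)C)C(=O)[C@@H]1CCCCN=P(c1ccccc1)(c1ccccc1)c1ccccc1 | intermediate
22 | seven-membered cyclic imine (C9a=N4, rings B, C and D closed, alkynyl chain on C1) | CC[C@H]1[C@H]2OC(=O)[C@@H](C)[C@H]2C(CC#CCO[Si](C)(C)C(C)(C)C)C3=NCCCC[C@H]13 | intermediate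
23 | (9R,10R,11R,12S,13S)-tetracyclic pyrrole (rings A–D) with 2-(tert-butyldimethylsilyloxy)ethyl on C3 | CC[C@H]1[C@H]2OC(=O)[C@@H](C)[C@H]2c2cc(CCO[Si](C)(C)C(C)(C)C)n3c2[C@@H]1CCCC3 | intermediate
24 | (9R,10R,11R,12S,13S)-tetracyclic pyrrole with 2-hydroxyethyl on C3 | CC[C@H]1[C@H]2OC(=O)[C@@H](C)[C@H]2c2cc(CCO)n3c2[C@@H]1CCCC3 | intermediate
25 | (9R,10R,11R,12S,13S)-tetracyclic pyrrole with 2-oxoethyl on C3 | CC[C@H]1[C@H]2OC(=O)[C@@H](C)[C@H]2c2cc(CC=O)n3c2[C@@H]1CCCC3 | intermediate
26 | (9R,10R,11R,12S,13S)-tetracyclic pyrrole with [(2R,3S)-3-methyl-4-oxooxetan-2-yl]methyl on C3 (cis-β-lactone) | CC[C@H]1[C@H]2OC(=O)[C@@H](C)[C@H]2c2cc(C[C@H]4OC(=O)[C@H]4C)n3c2[C@@H]1CCCC3 | intermediate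
27 | CNP0232452.1, (9R,10R,11R,12S,13S,18R,20S)-pentacyclic bis-lactone with a trans pendant lactone | CC[C@H]1[C@H]2OC(=O)[C@@H](C)[C@H]2c2cc([C@H]3C[C@H](C)C(=O)O3)n3c2[C@@H]1CCCC3 | target

**Step count and risks**

Total steps: 16. Longest linear sequence: 15 steps (steps 1–8 and 10–16; step 9 is a one-step side branch).

Step 16 (most at risk): the pyrrolyl group may migrate instead of hydride through a bridged cation, and stereochemical memory may be lost if the ion pair rotates before collapse or the product re-ionises at C18. Fallback, setting out from 26 and returning at 27: PhSeNa (from PhSeSePh and NaBH4) opens the β-lactone at C19 (alkyl–oxygen cleavage, SN2) to give the β-seleno acid F1; radical deselenation (Bu3SnH, AIBN) gives the saturated (S)-acid F2; DDQ in CH2Cl2 then effects oxidative lactonisation by hydride abstraction at the pyrrolylic C18 and capture by the carboxylic acid, giving 27. In this variant C18 rests only on 1,3-induction from C20, so the C18 epimer F3 would be separated and recycled by acid equilibration through the azafulvenium ion.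

Step 15: amine-mediated enolisation, self-condensation or enol O-acylation of the pyrrolylacetaldehyde may outrun the catalytic cycloaddition. Fallback, setting out from 25 and returning at 26: a boron aldol reaction of (S)-4-benzyl-3-propanoyloxazolidin-2-one (Bu2BOTf, iPr2NEt, −78 °C) gives the syn-aldol imide F4; LiOH/H2O2 removes the auxiliary to give the (2S,3R)-hydroxy acid F5; carboxyl activation with benzenesulfonyl chloride in pyridine closes the β-lactone with retention at C19 to give 26.

Step 12: aza-Wittig closure of the seven-membered imine at the doubly α-substituted ketone may be slow, and the gold-activated alkyne may undergo oxygen or 6-endo cyclisation instead. Fallback, setting out from 20 and returning at 23: ketone-assisted hydration of the alkyne ((Ph3P)AuNTf2, wet dioxane) gives the 1,4-diketone F6; Staudinger reduction (PMe3, THF/H2O) followed by Paal–Knorr condensation of the liberated amine with both ketones (AcOH, 50 °C) closes rings A and B to give 23.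

**Further compounds**

F1 | step 16 | (2R,3S)-2-methyl-3-(phenylselanyl)-4-(C3-pyrrolyl)butanoic acid on the tetracyclic core | CC[C@H]1[C@H]2OC(=O)[C@@H](C)[C@H]2c2cc(C[C@H]([Se]c4ccccc4)[C@H](C)C(O)=O)n3c2[C@@H]1CCCC3
F2 | step 16 | (S)-2-methyl-4-(C3-pyrrolyl)butanoic acid on the tetracyclic core | CC[C@H]1[C@H]2OC(=O)[C@@H](C)[C@H]2c2cc(CC[C@H](C)C(O)=O)n3c2[C@@H]1CCCC3
F3 | step 16 | C18 epimer of 27 (cis pendant lactone) | CC[C@H]1[C@H]2OC(=O)[C@@H](C)[C@H]2c2cc([C@@H]3C[C@H](C)C(=O)O3)n3c2[C@@H]1CCCC3
F4 | step 15 | syn-aldol imide, (S)-4-benzyl-3-[(2S,3R)-3-hydroxy-2-methyl-4-(C3-pyrrolyl)butanoyl]oxazolidin-2-one on the tetracyclic core | CC[C@H]1[C@H]2OC(=O)[C@@H](C)[C@H]2c2cc(C[C@@H](O)[C@H](C)C(=O)N4[C@@H](Cc5ccccc5)COC4=O)n3c2[C@@H]1CCCC3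
F5 | step 15 | (2S,3R)-3-hydroxy-2-methyl-4-(C3-pyrrolyl)butanoic acid on the tetracyclic core | CC[C@H]1[C@H]2OC(=O)[C@@H](C)[C@H]2c2cc(C[C@@H](O)[C@H](C)C(O)=O)n3c2[C@@H]1CCCC3
F6 | step 12 | azido 1,4-diketone, 6-(4-azidobutyl)-4-[4-(tert-butyldimethylsilyloxy)-2-oxobutyl] analogue of 20 | CC[C@H]1[C@H]2OC(=O)[C@@H](C)[C@H]2C(CC(=O)CCO[Si](C)(C)C(C)(C)C)C(=O)[C@@H]1CCCCN=[N+]=[N-]
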